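Readings and results are simulated with constants of no real substance, and the scatter is random.

I began from the times of reading, 12 min and 10 h, since the first asks for a comparison of two rates near the opening of the flask and the second for what that comparison has gathered as it drifts.

| flask | left-handed substrate | right-handed substrate | reagent | free catalyst | added ligand | remark | time |
|---|---|---|---|---|---|---|---|
| Friday's | 0.050 M | 0.050 M | 3 equiv (fed, over 3.0 h) | 8.5 mol% | 5.7 mM | run made earlier |  |
| Saturday's | 0.050 M | 0.050 M | 3 equiv (fed, over 3.0 h) | 34 mol% | 5.7 mM | run made earlier |  |
| flask | 0.050 M | 0.050 M | 3.00 equiv (fed, over 3.0 h) | 17 mol% | 5.7 mM |  | 10 h |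

| run | time / h | left-handed product / % | right-handed product / % | left-handed substrate / % |
|---|---|---|---|---|
| Friday's | 0.833 | 0 | 0 | 48.9 |
| Friday's | 2.00 | 5.2 | 2.0 | 46.4 |
| Friday's | 4.00 | 11.7 | 6.1 | 40.4 |
| Friday's | 10.0 | 22.9 | 12.9 | 31.7 |
| Saturday's | 1.33 | 5.2 | 2.9 | 44.5 |
| Saturday's | 4.00 | 17.9 | 8.8 | 34.7 |
| Saturday's | 6.00 | 22.7 | 12.6 | 32.5 |
| Saturday's | 10.0 | 27.1 | 14.9 | 28.3 |

(standard deviation of a reading: 0.5 percentage points)

* excess of left-handed product over right-handed product in the product at 12 min
* excess of left-handed product over right-handed product in the product at 10 h
* part of the left-handed substrate and right-handed substrate charged together that has reacted at 10 h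

- free catalyst is single-handed; left-handed substrate and right-handed substrate are mirror images of each other, charged as a racemate, each of them at the stated concentration
- steps under discussion: reagent + free catalyst + right-handed substrate -> free catalyst + right-handed product; reagent + free catalyst + left-handed substrate -> free catalyst + left-handed product; 2 free catalyst -> spent catalyst; left-handed substrate <-> right-handed substrate; free catalyst + added ligand <-> idle complex
- an excess is the difference of the two amounts in percent of their sum
- an excess is below zero if the other one leads

At 10.0 h in Friday's run, left-handed product and left-handed substrate together stood at 54.6%, above the half charged, so right-handed substrate was turning into left-handed substrate. At any moment the ratio of the two product rates is the selectivity factor times the ratio of left-handed to right-handed substrate. I therefore took each run's last product ratio and multiplied it by right-handed over left-handed substrate, the right-handed amount being what the balance leaves, and this late ratio stood in for the mean one. The readings gave 1.82 on Friday and 1.91 on Saturday, with a mean of 1.86. I called the opening excess the selectivity factor less one over the selectivity factor plus one, which is the product excess while the two substrates stand equal, and it came to 30.2%. But left-handed substrate goes faster, so the gathered excess drifts lower: Saturday's last reading gave 29.0%.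

The forecast gave 35%, 28.5% and 39%, its first value standing above my opening excess, and it reasoned that “the substrate is still racemic, so the product excess should equal this”.

The flask gave 30.6%, 29.3% and 40.4%, all within the forecast's margins.

    reagent + free catalyst + right-handed substrate → free catalyst + right-handed product (k = 0.0850 M⁻² s⁻¹)
    reagent + free catalyst + left-handed substrate → free catalyst + left-handed product (k = 0.160 M⁻² s⁻¹)
    2 free catalyst → spent catalyst (k = 0.0310 M⁻¹ s⁻¹)
    left-handed substrate ⇌ right-handed substrate (k = 1.60 × 10⁻⁴ s⁻¹)
    free catalyst + added ligand ⇌ idle complex, settled at all times (K = 80.0 M⁻¹)

In the flask, the half-life of left-handed substrate by its forward path to right-handed substrate alone was 1.2 h at 10.0 h, short against the 10 h of the run, and right-handed substrate led left-handed substrate by an excess of 1.71% among what was left of the two at 5.00 h, while the product excess fell 1.3 percentage points between 12 min and 10 h. The neighbouring flask with 7.50 equiv of reagent stood at 30.5% at 12 min, close to the opening excess of 30.2% that I had reckoned from the readings, and with 73.6% reacted at its end, its product excess had fallen 3.2 points to 27.3%.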